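(All runs are simulated for substances that don't exist, and the scatter is random.)

| flask | substrate | catalyst | temperature | remark | time |
|---|---|---|---|---|---|
| Thursday's | 14 mM | 10 µM | 45 °C | run made earlier |  |
| Wednesday's | 22 mM | 10 µM | 95 °C | run made earlier |  |
| Friday's | 10 mM | 5 µM | 45 °C | run made earlier |  |
| south-west | 10 mM | 10 µM | 140 °C |  | 3.0 min |
| north-west | 10 mM | 10 µM | 50 °C |  | 3.0 min |
| north | 10 mM | 10 µM | 80 °C |  | 3.0 min |
| south-east | 10 mM | 10 µM | 110 °C |  | 3.0 min |

| run | time / min | target / % | substrate / % |
|---|---|---|---|
| Thursday's | 50.0 | 85 | 4 |
| Thursday's | 90.0 | 84 | 5 |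
| Thursday's | 150 | 80 | 2 |
| Thursday's | 180 | 81 | 2 |
| Thursday's | 240 | 80 | 5 |
| Thursday's | 300 | 75 | 5 |
| Wednesday's | 2.00 | 79 | 12 |
| Wednesday's | 3.00 | 78 | 10 |
| Wednesday's | 5.00 | 70 | 9 |
| Wednesday's | 8.00 | 64 | 11 |
| Wednesday's | 12.0 | 52 | 7 |
| Wednesday's | 25.0 | 32 | 7 |
| Friday's | 60.0 | 80 | 6 |
| Friday's | 120 | 79 | 5 |
| Friday's | 150 | 82 | 0 |
| Friday's | 240 | 78 | 1 |
| Friday's | 300 | 74 | 5 |

(each reading ± 2 percentage points)



- the flask that comes out highest in amount of target, in percent of the substrate charged, or "all alike" when all lie within 1.5 percentage points (south-west / north-west / north / south-east / all alike)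
- target at the end, in percent of the substrate charged, south-west
- target at the end, in percent of the substrate charged, north-west
- target at the end, in percent of the substrate charged, north
- target at the end, in percent of the substrate charged, south-east

1. The first instants. The north flask began with 10 mM of substrate, 10 µM of catalyst and no target, at 80 °C. Wednesday's run, at 95 °C, already read 79% target and 12% substrate after 2.00 min, so I assumed that the north flask reached its plateau well within its 3.0 min.

2. The middle. For the plateau I took Thursday's first reading, 85% target with 4% substrate. That left 11 percentage points of the charge in neither column, a reading with its scatter. This plateau was the large term, and the correction to it was what I computed.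

3. The end. In the earlier runs target then fell, and I treated the fall as first-order. Wednesday's run went from 79% to 32% between 2.00 min and 25.0 min, which gave a loss constant of 0.0393 min⁻¹. Thursday's went from 85% to 75% between 50.0 min and 300 min, which gave 5.01 × 10⁻⁴ min⁻¹. Friday's run, at the same temperature as Thursday's with half of the catalyst and 10 mM of substrate, read 74% at 300 min against Thursday's 75%, so I took the loss to be independent of catalyst, though two settings differed between these runs.

4. Interpolating the logarithm of the constant straight in temperature gave 0.0106 min⁻¹ at 80 °C. Over 3.0 min that made 3.18%. I called this product of loss constant and time the loss share: while it is small, the part of the target that the loss takes at a given temperature in a given time. On the plateau it came to 2.7 points, so my figure for the north flask was 82.3%.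

5. The forecast gave 7% for south-west, 50% for north-west, 81% for north, a little below my figure, and 60% for south-east, with the words “The north flask should be highest.”

6. The flasks gave 2.44% south-west, 76.5% north-west, 84.4% north and 55.6% south-east, so north came out highest.

    substrate + catalyst ⇌ target + catalyst, rate k1*[substrate]*[catalyst] forward; the back reaction follows from the equilibrium constant (K = 25.0, k = 1250 L mol⁻¹ s⁻¹, Ea = 38.0 kJ mol⁻¹, ΔH = −27.0 kJ mol⁻¹)
    target + catalyst ⇌ isomer of the product + catalyst, rate k2*[catalyst]*[target] forward; the back reaction follows from the equilibrium constant (K = 0.140, k = 1650 L mol⁻¹ s⁻¹, Ea = 48.0 kJ mol⁻¹, ΔH = −27.0 kJ mol⁻¹)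
    target → over-reaction product (k = 8.03 × 10⁻⁶ s⁻¹, Ea = 100 kJ mol⁻¹)
    (constants at 50 °C)

The north flask held 2.56% of over-reaction product after 3.00 min, against my correction of 2.7 points. The neighbouring flask was the north flask with 0.0025 mM of catalyst, a quarter of the north flask's catalyst. Its temperature and time were unchanged, so its loss share was again 3.18%, and on its 73.9% of target that made 2.4 points. It held 1.68% of over-reaction product, less than that. Its target stood 10 points below the north flask's, and its substrate stood at 20.1% against 7.99% in the north flask.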